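The constants used here are made up; no experiment stands behind them.

**Reading time.** I read the amount of the open intermediate at the outlet or at the end of the run. It shows what step 4 has left of it.

| flask | substrate | partner | remark | time |
|---|---|---|---|---|
| winter | 44 mM | 1.05 equiv | one stirred flow tank at steady state, fed with the mixture as stated, mean residence time 1.5 h |  |
| summer | 44 mM (fed, over 1.20 h) | 1.05 equiv | all but substrate at the start; substrate goes in evenly over 1.20 h, the run ends at 1.5 h | 1.5 h |
| midnight | 44 mM | 1.05 equiv (fed, over 1.20 h) | a stirred flask in which partner is dosed at a steady rate over 1.20 h without added volume, worked up at 1.5 h | 1.5 h |
| noon | 44 mM | 1.05 equiv | everything together in a closed stirred flask, run for 1.5 h | 1.5 h |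

    substrate → open intermediate (k1 = 0.052 min⁻¹)
    partner → second intermediate (k2 = 0.20 min⁻¹)
    target ⇌ isomer of the product (K3 = 1.9, k3 = 0.19 min⁻¹)
    open intermediate + second intermediate → target (k4 = 0.24 M⁻¹ min⁻¹)

- the stated concentrations are those of everything mixed, before any reaction; amounts are the same in each set-up
- the feed brings no volume worth counting
- run time (summer): 1.5 h

1. the set-up with the highest amount of open intermediate at the outlet or at the end, in percent of the substrate put in ("none" if the first two lie within 2 percentage points) (winter / summer / midnight / noon / none)
2. amount of open intermediate at the outlet or at the end, in percent of the substrate put in, winter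
3. amount of open intermediate at the outlet or at the end, in percent of the substrate put in, summer
4. amount of open intermediate at the outlet or at the end, in percent of the substrate put in, midnight
5. amount of open intermediate at the outlet or at the end, in percent of the substrate put in, noon

**Which numbers.** Step 3 starts from target and gives nothing back to the open intermediate, so 1.9 and 0.19 min⁻¹ could stay rough. The mean life of partner by step 2 was 5.00 min, so an error of half in it moved my arrival times by 2.50 min. The mean life of substrate by step 1 was 19.2 min, so the same error moved them by 9.60 min. The number to know well was the coupling time, one over the constant of step 4 times the substrate charge: 94.7 min. That is longer than either mean life.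

**Frozen supply.** So I froze the supply. I let each intermediate appear whole at its mean arrival and started a clock at the later arrival. Substrate is the limiting reagent, and partner's excess e is 0.0500 of the charge. With s as the clock over the coupling time, the share left is e / ((1 + e) exp(e s) − 1).

**My reckoning.** In noon the clock ran 70.8 min, which gave 55.6 %. In midnight partner arrived on average at half the dosing time plus its mean life, so the clock ran 49.0 min. That gave 64.5 %, more than noon. I did not reckon winter or summer.

**The forecast.** It named midnight, with 50.2 % for winter, 62.4 % for summer, 66.4 % for midnight and 55.6 % for noon, the batch cases by “hand Simpson steps of 10 min”. My midnight figure lay below its value.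

**The result.** The best set-up was midnight, with 50.2 % for winter, 62.4 % for summer, 66.4 % for midnight and 55.6 % for noon.

**Longer clock.** In midnight the clock of 49.0 min was shorter than the coupling time of 94.7 min, and 66.4 % of the open intermediate stood at the end. Left until 15.0 h, the midnight clock ran 859 min, which is 9.07 coupling times, and the formula gave 7.66 %. The flask held 7.72 %.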